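**Plan**
1. Retrosynthetic cuts: the four O–Si bonds go last. The C8 side chain is traced back from the (R)-allylic alcohol through an epoxy iodide, a Sharpless epoxy alcohol and an (E)-enal to an 8-allyl group, whose C8–CH2 bond comes from a Claisen shift from O7.
2. Ring A is then cut at C7–C8 and C5–C6. This leaves a 5-aryl-2-methyl-4-pyranone-3-carboxylate (rings C and B) and methyl 5-methylhex-4-enoate (C6, C7 and the prenyl group).
3. Enabling feature: in ring C the carbon next to O1 (future C8a) carries a methyl group (future C8), and the carbon next to C4=O (future C4a) carries an ester (future C5). The C7–C6 unit of the hexenoate bridges these two groups, so ring A must form with oxygen on C5 and C7, prenyl on C6 and hydrogen only on C8.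
4. Forward order of rings: B (bought with 3,4-dihydroxyphenylacetic acid), then C (step 3), then A (step 5). The C8 chain is grown afterwards.
5. Stereochemistry: the single stereocentre comes from the Sharpless epoxidation with D-(−)-diisopropyl tartrate (step 11), and its C–O bond is not touched afterwards.

Key step: step 5

Remark: TBS = tert-butyldimethylsilyl. From compound 13 on, chromen-4-one (isoflavone) numbering is used. The stereocentre of the target SMILES is read as R (OH > isopropenyl > CH2–aryl > H).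

Step 1
Reactants: 1 3,4-dihydroxyphenylacetic acid
Product: 2 tert-butyldimethylsilyl 2-[3,4-bis(tert-butyldimethylsilyloxy)phenyl]acetate
Conditions: TBSCl (3.6 equiv), imidazole (7 equiv), DMF, 23 °C
Reagents that add atoms: tert-butyldimethylsilyl chloride, CC(C)(C)[Si](C)(C)Cl
Why: Standard silylation with TBSCl and imidazole caps both phenols and the acid, and the silyl ester is wanted as the handle for step 2.

Step 2
Reactants: 2 tert-butyldimethylsilyl 2-[3,4-bis(tert-butyldimethylsilyloxy)phenyl]acetate; 3 methyl acetoacetate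
Product: 5 methyl 2-acetyl-4-[3,4-bis(tert-butyldimethylsilyloxy)phenyl]-3-oxobutanoate, via arylacetyl chloride 4 (not isolated)
Conditions: (COCl)2 (1.2 equiv), DMF (cat.), CH2Cl2, 0 → 23 °C, concentrate; then 3 (1.1 equiv), MgCl2 (1.1 equiv), pyridine (2.2 equiv), CH2Cl2, 0 → 23 °C; cold 1 M HCl
Reagents that add atoms: oxalyl chloride, O=C(Cl)C(=O)Cl (supplies the chlorine of 4; none of its atoms stays in 5)
Why: The chloroiminium species from oxalyl chloride and DMF turns a silyl ester into the acid chloride without free HCl, and the magnesium chelate of 3 formed by soft enolisation is acylated on carbon, pyridine being too weak a base to make the aryl ketene.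

Step 3
Reactants: 5 methyl 2-acetyl-4-[3,4-bis(tert-butyldimethylsilyloxy)phenyl]-3-oxobutanoate
Product: 7 methyl 5-[3,4-bis(tert-butyldimethylsilyloxy)phenyl]-2-methyl-4-oxo-4H-pyran-3-carboxylate, via enaminone 6 (not isolated)
Conditions: Me2NCH(OMe)2 (1.1 equiv), toluene, 80 °C, evaporate; then TFA (3 equiv), CH2Cl2, 0 → 23 °C
Reagents that add atoms: N,N-dimethylformamide dimethyl acetal, COC(OC)N(C)C
Why: This is an amide acetal condensation followed by addition–elimination ring closure, as in the deoxybenzoin-to-isoflavone conversion and in the chemistry of 3-acyl-4-hydroxy-2-pyranones: the benzylic methylene is the more acidic flanking position and forms enaminone 6, and acid lets the enol oxygen of the acetyl group displace dimethylamine to give the 4-pyranone.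

Step 4
Reactants: 8 2-methylbut-3-en-2-ol; 9 trimethyl orthoacetate
Product: 11 methyl 5-methylhex-4-enoate, via ketene acetal 10 (not isolated)
Conditions: 9 (3 equiv), EtCO2H (5 mol %), 110 → 140 °C, MeOH distilled off
Reagents that add atoms: none
Why: In this Johnson–Claisen rearrangement, acid-catalysed exchange and loss of methanol give ketene acetal 10, whose [3,3] shift moves the tertiary allyl unit onto carbon and leaves the trisubstituted, prenyl-type double bond.

Step 5
Reactants: 7 methyl 5-[3,4-bis(tert-butyldimethylsilyloxy)phenyl]-2-methyl-4-oxo-4H-pyran-3-carboxylate; 11 methyl 5-methylhex-4-enoate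
Product: 13 3-[3,4-bis(tert-butyldimethylsilyloxy)phenyl]-5,7-dihydroxy-6-(3-methylbut-2-enyl)-4H-chromen-4-one, via acylmethyl pyranone 12 (not isolated)
Conditions: LDA (1.05 equiv), THF, −78 °C; 11 (1.5 equiv), −78 → 23 °C; recool, LDA (3.0 equiv), −78 → 0 °C; AcOH, −78 °C
Reagents that add atoms: none
Why: Proposed new method: one equivalent of LDA removes a proton from the 2-methyl group of 7 to give a dienolate spread over the C4 carbonyl and the C3 ester; this anion is too weak a base to enolise 11, so on warming its exocyclic carbon adds to the ester carbonyl of 11 (Claisen condensation, C7–C8), and the methoxide released deprotonates the doubly activated methylene of 12, which draws the equilibrium forward without consuming a second molecule of 7. The second charge of LDA removes a proton from the prenyl-bearing alpha' carbon of this mono-anion, as in the dianion chemistry of 1,3-dicarbonyl compounds, and the new, more reactive enolate terminus attacks the adjacent C3 ester (Dieckmann condensation, C5–C6). Ring A closes in the favoured 6-(enolendo)-exo-trig mode, and loss of methoxide followed by tautomerisation to the dilithium resorcinolate makes the sequence irreversible. The closest known reaction types are the acylation of lateral 2-methyl-4-pyranone anions with esters, the Staunton–Weinreb annulation of ortho-toluate anions and the base-induced closure of 2-(2-oxoalkyl)benzoates to naphthalene-1,3-diols, but their combination on a pyranone ester has no direct precedent. No stereocentre is formed. The step needs C- over O-acylation and reaction at the exocyclic carbon rather than at C3 (secured by the reversibility of ester acyl transfer, since only adduct 12 can be trapped by deprotonation), and it needs a single closure mode (secured by connectivity, since the C8 carbanion cannot reach the ester and the alpha' enolate can reach it only through a six-membered ring).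

Step 6
Reactants: 13 3-[3,4-bis(tert-butyldimethylsilyloxy)phenyl]-5,7-dihydroxy-6-(3-methylbut-2-enyl)-4H-chromen-4-one
Product: 14 7-allyloxy-3-[3,4-bis(tert-butyldimethylsilyloxy)phenyl]-5-hydroxy-6-(3-methylbut-2-enyl)-4H-chromen-4-one
Conditions: allyl alcohol (1.5 equiv), PPh3 (1.5 equiv), DIAD (1.5 equiv), THF, 0 → 23 °C
Reagents that add atoms: allyl alcohol, C=CCO
Why: In this Mitsunobu etherification the 7-OH is the acidic, non-chelated phenol while the 5-OH is held in a hydrogen bond to C4=O, and the neutral medium avoids base-induced loss or migration of silyl groups.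

Step 7
Reactants: 14 7-allyloxy-3-[3,4-bis(tert-butyldimethylsilyloxy)phenyl]-5-hydroxy-6-(3-methylbut-2-enyl)-4H-chromen-4-one
Product: 15 8-allyl-3-[3,4-bis(tert-butyldimethylsilyloxy)phenyl]-5,7-dihydroxy-6-(3-methylbut-2-enyl)-4H-chromen-4-one
Conditions: PhNEt2, 200 °C, sealed tube, argon
Reagents that add atoms: none
Why: In this aromatic Claisen rearrangement C6 is blocked by prenyl (a shift there is reversible), so the [3,3] shift ends at C8 and enolisation restores ring A, while the basic solvent prevents acid-induced chroman formation from the ortho-prenylphenol.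

Step 8
Reactants: 15 8-allyl-3-[3,4-bis(tert-butyldimethylsilyloxy)phenyl]-5,7-dihydroxy-6-(3-methylbut-2-enyl)-4H-chromen-4-one
Product: 16 8-allyl-3-[3,4-bis(tert-butyldimethylsilyloxy)phenyl]-5,7-bis(tert-butyldimethylsilyloxy)-6-(3-methylbut-2-enyl)-4H-chromen-4-one
Conditions: TBSOTf (3 equiv), 2,6-lutidine (5 equiv), CH2Cl2, 0 → 23 °C
Reagents that add atoms: tert-butyldimethylsilyl triflate, CC(C)(C)[Si](C)(C)OS(=O)(=O)C(F)(F)F
Why: The silyl triflate is reactive enough for the di-ortho-substituted 7-OH and the chelated 5-OH, and free phenols must be absent in step 11 because the 5-OH/C4=O pair would bind titanium.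

Step 9
Reactants: 16 8-allyl-3-[3,4-bis(tert-butyldimethylsilyloxy)phenyl]-5,7-bis(tert-butyldimethylsilyloxy)-6-(3-methylbut-2-enyl)-4H-chromen-4-one
Product: 17 (E)-4-{3-[3,4-bis(tert-butyldimethylsilyloxy)phenyl]-5,7-bis(tert-butyldimethylsilyloxy)-6-(3-methylbut-2-enyl)-4-oxo-4H-chromen-8-yl}-2-methylbut-2-enal
Conditions: methacrolein (10 equiv), second-generation Hoveyda–Grubbs catalyst (5 mol %), 1,4-benzoquinone (10 mol %), CH2Cl2, 40 °C
Reagents that add atoms: methacrolein, C=C(C)C=O
Why: In this olefin cross-metathesis the monosubstituted allyl olefin reacts fast, the trisubstituted prenyl olefin between two silyloxy groups reacts slowly, the trisubstituted enal forms as the E isomer under thermodynamic control, and benzoquinone suppresses hydride-induced migration of the allyl double bond.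

Step 10
Reactants: 17 (E)-4-{3-[3,4-bis(tert-butyldimethylsilyloxy)phenyl]-5,7-bis(tert-butyldimethylsilyloxy)-6-(3-methylbut-2-enyl)-4-oxo-4H-chromen-8-yl}-2-methylbut-2-enal
Product: 18 3-[3,4-bis(tert-butyldimethylsilyloxy)phenyl]-5,7-bis(tert-butyldimethylsilyloxy)-8-[(E)-4-hydroxy-3-methylbut-2-enyl]-6-(3-methylbut-2-enyl)-4H-chromen-4-one
Conditions: NaBH4 (1.0 equiv), CeCl3·7H2O (1.1 equiv), MeOH/THF, −40 °C
Reagents that add atoms: none
Why: Under Luche conditions the cerium-modified borohydride reduces the enal in the 1,2 sense within minutes, whereas the chromenone carbonyl is a hindered vinylogous ester and is left alone.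

Step 11
Reactants: 18 3-[3,4-bis(tert-butyldimethylsilyloxy)phenyl]-5,7-bis(tert-butyldimethylsilyloxy)-8-[(E)-4-hydroxy-3-methylbut-2-enyl]-6-(3-methylbut-2-enyl)-4H-chromen-4-one
Product: 19 3-[3,4-bis(tert-butyldimethylsilyloxy)phenyl]-5,7-bis(tert-butyldimethylsilyloxy)-8-{[(2R,3R)-3-(hydroxymethyl)-3-methyloxiran-2-yl]methyl}-6-(3-methylbut-2-enyl)-4H-chromen-4-one
Conditions: Ti(OiPr)4 (20 mol %), D-(−)-diisopropyl tartrate (24 mol %), t-BuOOH (2 equiv, decane), 4 Å MS, CH2Cl2, −20 °C
Reagents that add atoms: tert-butyl hydroperoxide, CC(C)(C)OO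
Why: In the Sharpless asymmetric epoxidation only the allylic alcohol binds to the titanium tartrate, so the prenyl and chromenone double bonds stay untouched, and for (E)-2-methyl-3-alkylallyl alcohols the D-(−)-tartrate catalyst gives the (2R,3R)-epoxy alcohol (the L-(+)-ligand gives the 2S,3S series), which sets the future carbinol carbon as R.

Step 12
Reactants: 19 3-[3,4-bis(tert-butyldimethylsilyloxy)phenyl]-5,7-bis(tert-butyldimethylsilyloxy)-8-{[(2R,3R)-3-(hydroxymethyl)-3-methyloxiran-2-yl]methyl}-6-(3-methylbut-2-enyl)-4H-chromen-4-one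
Product: 20 3-[3,4-bis(tert-butyldimethylsilyloxy)phenyl]-5,7-bis(tert-butyldimethylsilyloxy)-8-{[(2R,3S)-3-(iodomethyl)-3-methyloxiran-2-yl]methyl}-6-(3-methylbut-2-enyl)-4H-chromen-4-one
Conditions: PPh3 (1.5 equiv), imidazole (2 equiv), I2 (1.4 equiv), THF, 0 °C, dark
Reagents that add atoms: iodine, II
Why: This Appel-type iodination replaces the primary hydroxyl by SN2 under nearly neutral conditions that spare the epoxide, silyl ethers and olefins, and the new descriptor at the quaternary carbon reflects a change of CIP priority only.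

Step 13
Reactants: 20 3-[3,4-bis(tert-butyldimethylsilyloxy)phenyl]-5,7-bis(tert-butyldimethylsilyloxy)-8-{[(2R,3S)-3-(iodomethyl)-3-methyloxiran-2-yl]methyl}-6-(3-methylbut-2-enyl)-4H-chromen-4-one
Product: 21 3-[3,4-bis(tert-butyldimethylsilyloxy)phenyl]-5,7-bis(tert-butyldimethylsilyloxy)-8-[(2R)-2-hydroxy-3-methylbut-3-enyl]-6-(3-methylbut-2-enyl)-4H-chromen-4-one
Conditions: Zn dust (activated, 10 equiv), EtOH/THF, 60 °C; aq. NH4Cl
Reagents that add atoms: none
Why: Zinc inserts into the C–I bond and the beta-oxido organozinc fragments (reductive epoxide opening, a Boord-type elimination), which breaks only the C–O bond at the quaternary carbon, so the secondary C–O bond keeps its R configuration and the isopropenyl group appears.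

Step 14
Reactants: 21 3-[3,4-bis(tert-butyldimethylsilyloxy)phenyl]-5,7-bis(tert-butyldimethylsilyloxy)-8-[(2R)-2-hydroxy-3-methylbut-3-enyl]-6-(3-methylbut-2-enyl)-4H-chromen-4-one
Product: 22 3-(3,4-dihydroxyphenyl)-5,7-dihydroxy-8-[(2R)-2-hydroxy-3-methylbut-3-enyl]-6-(3-methylbut-2-enyl)-4H-chromen-4-one (CNP0236775.1)
Conditions: TBAF (6 equiv), AcOH (6 equiv), THF, 0 °C, argon
Reagents that add atoms: none
Why: Fluoride-induced desilylation buffered with acetic acid frees all four phenols without the acid that would cyclise the ortho-prenyl or ionise the allylic alcohol, and without the free base that would expose the catechol to oxidation.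

**Compound list**
1 | 3,4-dihydroxyphenylacetic acid | O=C(O)Cc1ccc(O)c(O)c1 | starting material
2 | tert-butyldimethylsilyl 2-[3,4-bis(tert-butyldimethylsilyloxy)phenyl]acetate | CC(C)(C)[Si](C)(C)OC(=O)Cc1ccc(O[Si](C)(C)C(C)(C)C)c(O[Si](C)(C)C(C)(C)C)c1 | intermediate
3 | methyl acetoacetate | COC(=O)CC(C)=O | starting material
4 | 2-[3,4-bis(tert-butyldimethylsilyloxy)phenyl]acetyl chloride | O=C(Cl)Cc1ccc(O[Si](C)(C)C(C)(C)C)c(O[Si](C)(C)C(C)(C)C)c1 | intermediate
5 | methyl 2-acetyl-4-[3,4-bis(tert-butyldimethylsilyloxy)phenyl]-3-oxobutanoate (enolised; drawn as the triketo form) | COC(=O)C(C(C)=O)C(=O)Cc1ccc(O[Si](C)(C)C(C)(C)C)c(O[Si](C)(C)C(C)(C)C)c1 | intermediate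
6 | methyl 2-acetyl-4-[3,4-bis(tert-butyldimethylsilyloxy)phenyl]-5-(dimethylamino)-3-oxopent-4-enoate (double-bond geometry not defined) | COC(=O)C(C(C)=O)C(=O)C(=CN(C)C)c1ccc(O[Si](C)(C)C(C)(C)C)c(O[Si](C)(C)C(C)(C)C)c1 | intermediate
7 | methyl 5-[3,4-bis(tert-butyldimethylsilyloxy)phenyl]-2-methyl-4-oxo-4H-pyran-3-carboxylate | COC(=O)c1c(C)occ(-c2ccc(O[Si](C)(C)C(C)(C)C)c(O[Si](C)(C)C(C)(C)C)c2)c1=O | intermediate
8 | 2-methylbut-3-en-2-ol | C=CC(C)(C)O | starting material
9 | trimethyl orthoacetate | COC(C)(OC)OC | starting material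
10 | 3-[(1-methoxyethenyl)oxy]-3-methylbut-1-ene | C=CC(C)(C)OC(=C)OC | intermediate
11 | methyl 5-methylhex-4-enoate | COC(=O)CCC=C(C)C | intermediate
12 | methyl 5-[3,4-bis(tert-butyldimethylsilyloxy)phenyl]-2-(6-methyl-2-oxohept-5-enyl)-4-oxo-4H-pyran-3-carboxylate | COC(=O)c1c(CC(=O)CCC=C(C)C)occ(-c2ccc(O[Si](C)(C)C(C)(C)C)c(O[Si](C)(C)C(C)(C)C)c2)c1=O | intermediate
13 | 3-[3,4-bis(tert-butyldimethylsilyloxy)phenyl]-5,7-dihydroxy-6-(3-methylbut-2-enyl)-4H-chromen-4-one | CC(C)=CCc1c(O)cc2occ(-c3ccc(O[Si](C)(C)C(C)(C)C)c(O[Si](C)(C)C(C)(C)C)c3)c(=O)c2c1O | intermediate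
14 | 7-allyloxy-3-[3,4-bis(tert-butyldimethylsilyloxy)phenyl]-5-hydroxy-6-(3-methylbut-2-enyl)-4H-chromen-4-one | C=CCOc1cc2occ(-c3ccc(O[Si](C)(C)C(C)(C)C)c(O[Si](C)(C)C(C)(C)C)c3)c(=O)c2c(O)c1CC=C(C)C | intermediate
15 | 8-allyl-3-[3,4-bis(tert-butyldimethylsilyloxy)phenyl]-5,7-dihydroxy-6-(3-methylbut-2-enyl)-4H-chromen-4-one | C=CCc1c(O)c(CC=C(C)C)c(O)c2c(=O)c(-c3ccc(O[Si](C)(C)C(C)(C)C)c(O[Si](C)(C)C(C)(C)C)c3)coc12 | intermediate
16 | 8-allyl-3-[3,4-bis(tert-butyldimethylsilyloxy)phenyl]-5,7-bis(tert-butyldimethylsilyloxy)-6-(3-methylbut-2-enyl)-4H-chromen-4-one | C=CCc1c(O[Si](C)(C)C(C)(C)C)c(CC=C(C)C)c(O[Si](C)(C)C(C)(C)C)c2c(=O)c(-c3ccc(O[Si](C)(C)C(C)(C)C)c(O[Si](C)(C)C(C)(C)C)c3)coc12 | intermediate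
17 | (E)-enal: 8-[(E)-3-methyl-4-oxobut-2-enyl] analogue of 16 | O=C/C(C)=C/Cc1c(O[Si](C)(C)C(C)(C)C)c(CC=C(C)C)c(O[Si](C)(C)C(C)(C)C)c2c(=O)c(-c3ccc(O[Si](C)(C)C(C)(C)C)c(O[Si](C)(C)C(C)(C)C)c3)coc12 | intermediate
18 | (E)-allylic alcohol: 8-[(E)-4-hydroxy-3-methylbut-2-enyl] analogue of 16 | OC/C(C)=C/Cc1c(O[Si](C)(C)C(C)(C)C)c(CC=C(C)C)c(O[Si](C)(C)C(C)(C)C)c2c(=O)c(-c3ccc(O[Si](C)(C)C(C)(C)C)c(O[Si](C)(C)C(C)(C)C)c3)coc12 | intermediate
19 | epoxy alcohol: 8-{[(2R,3R)-3-(hydroxymethyl)-3-methyloxiran-2-yl]methyl} analogue of 16 | OC[C@@]4(C)O[C@@H]4Cc1c(O[Si](C)(C)C(C)(C)C)c(CC=C(C)C)c(O[Si](C)(C)C(C)(C)C)c2c(=O)c(-c3ccc(O[Si](C)(C)C(C)(C)C)c(O[Si](C)(C)C(C)(C)C)c3)coc12 | intermediate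
20 | epoxy iodide: 8-{[(2R,3S)-3-(iodomethyl)-3-methyloxiran-2-yl]methyl} analogue of 16 | IC[C@@]4(C)O[C@@H]4Cc1c(O[Si](C)(C)C(C)(C)C)c(CC=C(C)C)c(O[Si](C)(C)C(C)(C)C)c2c(=O)c(-c3ccc(O[Si](C)(C)C(C)(C)C)c(O[Si](C)(C)C(C)(C)C)c3)coc12 | intermediate
21 | tetrasilyl ether of the target: 8-[(2R)-2-hydroxy-3-methylbut-3-enyl] analogue of 16 | C=C(C)[C@H](O)Cc1c(O[Si](C)(C)C(C)(C)C)c(CC=C(C)C)c(O[Si](C)(C)C(C)(C)C)c2c(=O)c(-c3ccc(O[Si](C)(C)C(C)(C)C)c(O[Si](C)(C)C(C)(C)C)c3)coc12 | intermediate
22 | 3-(3,4-dihydroxyphenyl)-5,7-dihydroxy-8-[(2R)-2-hydroxy-3-methylbut-3-enyl]-6-(3-methylbut-2-enyl)-4H-chromen-4-one | C=C(C)[C@H](O)Cc1c(O)c(CC=C(C)C)c(O)c2c(=O)c(-c3ccc(O)c(O)c3)coc12 | target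

**Step count**
Total steps: 14. Longest linear sequence: 13 (steps 1–3 and 5–14). Step 4 is a one-step branch.

**Steps most likely to fail**

1. Step 5 (new method).
   - What may go wrong: the doubly stabilised lateral anion may add too slowly to an unactivated ester. Other processes could then take over on warming, namely methoxide-induced loss of aryl silyl groups, conjugate attack at the unsubstituted C6 of the pyranone with ring opening, or a stall after the first acylation.
   - Fallback: this route uses known chemistry only, gives up the annulation, sets out from 1 and comes back at 13. Friedel–Crafts acylation of phloroglucinol with 1 in BF3·OEt2 should give 2-(3,4-dihydroxyphenyl)-1-(2,4,6-trihydroxyphenyl)ethanone F1. Vilsmeier-type formylation and closure (DMF, MsCl, BF3·OEt2) should give orobol F2, the symmetry of the phloroglucinol ring leaving no choice of phenol. TBSCl and imidazole silylate every hydroxyl except the chelated 5-OH to give 7,3',4'-tri-O-TBS-orobol F3. Benzyltrimethylammonium dichloroiodate with CaCO3 iodinates ortho to the free 5-OH to give the 6-iodide F4. Stille coupling with tributyl(3-methylbut-2-enyl)stannane and Pd(PPh3)4 gives the 6-prenyl tri-silyl ether F5. Brief treatment with K2CO3 in MeOH at 0 °C removes the 7-O-silyl group, which is a vinylogous silyl ester and the most labile of the three, to give 13.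

2. Step 3.
   - What may go wrong: the acidic tricarbonyl may be deacetylated by methanol or dimethylamine, or O-methylated by the amide acetal. Condensation may also occur at the acetyl methyl group, or go on at the acidic 2-methyl group of the product.
   - Fallback: this route masks the acetyl group before the one-carbon unit is brought in. It sets out from 3 and from 4 (made from 2 as in step 2) and comes back at 7. Condensation of 3 with pyrrolidine gives methyl (E)-3-(pyrrolidin-1-yl)but-2-enoate F6. Its nucleophilic C2 is acylated by 4 (Et3N, CH2Cl2) to give methyl 4-[3,4-bis(tert-butyldimethylsilyloxy)phenyl]-3-oxo-2-[1-(pyrrolidin-1-yl)ethylidene]butanoate F7, which has no acidic enol. LiN(SiMe3)2 removes a benzylic proton and ethyl formate gives the formyl ketone methyl 4-[3,4-bis(tert-butyldimethylsilyloxy)phenyl]-3,5-dioxo-2-[1-(pyrrolidin-1-yl)ethylidene]pentanoate F8. On acidification F8 closes through its formyl enol oxygen, with loss of pyrrolidine, to 7.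

3. Step 9.
   - What may go wrong: competing metathesis at the prenyl double bond, migration of the allyl double bond into conjugation, or sluggish coupling with the 1,1-disubstituted partner.
   - Fallback: this route forms the C8–CH2 bond by palladium catalysis instead. It sets out from 13, by-passes steps 6 to 10 and comes back at 18. TBSOTf and 2,6-lutidine give the 5,7-bis-silyl ether F9. N-iodosuccinimide in MeCN iodinates the only free position of ring A to give the 8-iodide F10, and no free phenol is left that could trap an iodonium ion on the prenyl group. Coupling of F10 with 2-methyl-2-vinyloxirane under Pd(OAc)2, HCO2Na, Bu4NCl and iPr2NEt in DMA proceeds by aryl-palladium addition to the vinyl group and beta-oxygen elimination with opening of the epoxide, and formate returns the metal to the zerovalent state. This gives 18 together with its Z isomer. The Z isomer must be removed before step 11, because it would lead to the opposite configuration at the carbinol carbon.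

**Further compounds**
F1 | step 5 | 2-(3,4-dihydroxyphenyl)-1-(2,4,6-trihydroxyphenyl)ethanone | O=C(Cc1ccc(O)c(O)c1)c1c(O)cc(O)cc1O
F2 | step 5 | orobol, 3-(3,4-dihydroxyphenyl)-5,7-dihydroxy-4H-chromen-4-one | O=c1c(-c2ccc(O)c(O)c2)coc2cc(O)cc(O)c12
F3 | step 5 | 7,3',4'-tri-O-TBS-orobol | O=c1c(-c2ccc(O[Si](C)(C)C(C)(C)C)c(O[Si](C)(C)C(C)(C)C)c2)coc2cc(O[Si](C)(C)C(C)(C)C)cc(O)c12
F4 | step 5 | 6-iodo-7,3',4'-tri-O-TBS-orobol | O=c1c(-c2ccc(O[Si](C)(C)C(C)(C)C)c(O[Si](C)(C)C(C)(C)C)c2)coc2cc(O[Si](C)(C)C(C)(C)C)c(I)c(O)c12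
F5 | step 5 | 6-(3-methylbut-2-enyl)-7,3',4'-tri-O-TBS-orobol | O=c1c(-c2ccc(O[Si](C)(C)C(C)(C)C)c(O[Si](C)(C)C(C)(C)C)c2)coc2cc(O[Si](C)(C)C(C)(C)C)c(CC=C(C)C)c(O)c12
F6 | step 3 | methyl (E)-3-(pyrrolidin-1-yl)but-2-enoate | COC(=O)/C=C(\C)N1CCCC1
F7 | step 3 | methyl 4-[3,4-bis(tert-butyldimethylsilyloxy)phenyl]-3-oxo-2-[1-(pyrrolidin-1-yl)ethylidene]butanoate | COC(=O)C(C(=O)Cc1ccc(O[Si](C)(C)C(C)(C)C)c(O[Si](C)(C)C(C)(C)C)c1)=C(C)N1CCCC1
F8 | step 3 | methyl 4-[3,4-bis(tert-butyldimethylsilyloxy)phenyl]-3,5-dioxo-2-[1-(pyrrolidin-1-yl)ethylidene]pentanoate | COC(=O)C(C(=O)C(C=O)c1ccc(O[Si](C)(C)C(C)(C)C)c(O[Si](C)(C)C(C)(C)C)c1)=C(C)N1CCCC1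
F9 | step 9 | 3-[3,4-bis(tert-butyldimethylsilyloxy)phenyl]-5,7-bis(tert-butyldimethylsilyloxy)-6-(3-methylbut-2-enyl)-4H-chromen-4-one | CC(C)=CCc1c(O[Si](C)(C)C(C)(C)C)cc2occ(-c3ccc(O[Si](C)(C)C(C)(C)C)c(O[Si](C)(C)C(C)(C)C)c3)c(=O)c2c1O[Si](C)(C)C(C)(C)C
F10 | step 9 | 8-iodo derivative of F9 | CC(C)=CCc1c(O[Si](C)(C)C(C)(C)C)c(I)c2occ(-c3ccc(O[Si](C)(C)C(C)(C)C)c(O[Si](C)(C)C(C)(C)C)c3)c(=O)c2c1O[Si](C)(C)C(C)(C)C
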